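**Plan**

- Retrosynthesis: with ring B kept as benzyl ethers, ring C is cut at O1–C2 (cyclodehydration of a 1,3-dicarbonyl equivalent). That equivalent is hidden as a 3,5-diarylisoxazole, which is cut at C3–C4 and at its temporary O–C2 bond into an aryl nitrile oxide and a terminal arylacetylene.
- Enabling feature: C4 sits on C4a, and both ring A neighbours of C4a (C5 and C8a) carry oxygen, so a nitrile oxide on the C4 carbon has both ortho positions blocked and cannot dimerise. C3, C2 and ring B are an ethynylarene, and ring A is symmetric about the C4a–C7 axis, so either ortho oxygen can become O1.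
- Forward order: the ring A fragment comes from 1,2,3-trimethoxybenzene (steps 1–6) and the ring B alkyne from 2,4-dihydroxybenzaldehyde (steps 7–8). The isoxazole ring forms in step 9, is opened at N–O in step 10, ring C closes in step 11, and the benzyl ethers leave last (step 12).
- Stereochemistry: the target has no stereocentre. The selectivity issues are the regiochemistry of the cycloaddition and the direction of ring C closure; the latter is fixed by keeping ring B benzylated until ring C exists.

Key step: step 9

Remark on the chemistry: oxime 8 and chloride 9 are drawn as single geometric isomers for definiteness; this geometry is lost when the nitrile oxide forms.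

**Route**

Step 1
Reactants: 1 1,2,3-trimethoxybenzene
Product: 2 1,5-dibromo-2,3,4-trimethoxybenzene
Conditions: NBS (2.2 equiv), MeCN, 0 °C to 50 °C
Reagents that add atoms: N-bromosuccinimide, O=C1CCC(=O)N1Br
Why: Electrophilic aromatic bromination should go twice at the two equivalent positions that are para to one outer methoxy group and ortho to the other, because the remaining position is activated only by the twisted central methoxy group.

Step 2
Reactants: 2 1,5-dibromo-2,3,4-trimethoxybenzene
Product: 4 4,5,6-trimethoxybenzene-1,3-diol, via bis(pinacolboronate) 3 (not isolated)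
Conditions: B2pin2 (2.6 equiv), PdCl2(dppf) (5 mol%), KOAc, 1,4-dioxane, 90 °C; then Celite filtration, THF, aq NaOH, 30% H2O2, 0 °C to rt, argon
Reagents that add atoms: hydrogen peroxide, OO
Why: A twofold Miyaura borylation of the aryl bromides followed by alkaline peroxide oxidation (aryl migration from boron to oxygen) is the standard way from aryl bromides to phenols and should tolerate the methyl ethers.

Step 3
Reactants: 4 4,5,6-trimethoxybenzene-1,3-diol
Product: 5 1,2,3-trimethoxy-4,6-bis(methoxymethoxy)benzene
Conditions: MOMCl (3 equiv), K2CO3, acetone, 0 °C to rt, argon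
Reagents that add atoms: chloromethyl methyl ether, COCCl
Why: Williamson-type O-alkylation of both phenoxides with the hard α-chloro ether gives the bis-MOM ether, whose acetal oxygens later direct lithiation and are removable by acid that leaves benzyl ethers alone.

Step 4
Reactants: 5 1,2,3-trimethoxy-4,6-bis(methoxymethoxy)benzene
Product: 7 3,4,5-trimethoxy-2,6-bis(methoxymethoxy)benzaldehyde, via aryllithium 6 (not isolated)
Conditions: n-BuLi (1.2 equiv), THF, 0 °C; DMF, 0 °C to rt; H2O
Reagents that add atoms: N,N-dimethylformamide, CN(C)C=O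
Why: Directed ortho-metalation removes the only ring hydrogen, which lies between two chelating OMOM groups, and the aryllithium is formylated by DMF (Bouveault-type formylation).

Step 5
Reactants: 7 3,4,5-trimethoxy-2,6-bis(methoxymethoxy)benzaldehyde
Product: 8 (E)-3,4,5-trimethoxy-2,6-bis(methoxymethoxy)benzaldehyde oxime
Conditions: NH2OH (50 wt% in H2O), EtOH, 60 °C
Reagents that add atoms: hydroxylamine, NO
Why: Oxime condensation with free hydroxylamine works on hindered 2,6-disubstituted benzaldehydes and avoids acid, so the MOM acetals should survive.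

Step 6
Reactants: 8 (E)-3,4,5-trimethoxy-2,6-bis(methoxymethoxy)benzaldehyde oxime
Product: 10 3,4,5-trimethoxy-2,6-bis(methoxymethoxy)benzonitrile oxide, via hydroximoyl chloride 9 (not isolated)
Conditions: aq NaOCl (1.3 equiv), CH2Cl2, 0 °C; product crystallised cold and stored at −20 °C
Reagents that add atoms: none
Why: Hypochlorite oxidation of an aldoxime chlorinates the oxime carbon and the basic two-phase medium removes HCl (1,3-dehydrochlorination); the ring has no free position to chlorinate, and the two ortho OMOM groups should make the nitrile oxide isolable like other 2,6-disubstituted benzonitrile oxides.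

Step 7
Reactants: 11 2,4-dihydroxybenzaldehyde
Product: 12 2,4-bis(benzyloxy)benzaldehyde
Conditions: BnBr (2.4 equiv), K2CO3, DMF, 70 °C
Reagents that add atoms: benzyl bromide, BrCc1ccccc1
Why: Williamson ether synthesis, with heating so that the hydrogen-bonded ortho hydroxyl is also alkylated.

Step 8
Reactants: 12 2,4-bis(benzyloxy)benzaldehyde
Product: 13 2,4-bis(benzyloxy)-1-ethynylbenzene
Conditions: dimethyl (1-diazo-2-oxopropyl)phosphonate (1.5 equiv), K2CO3, MeOH/THF, 0 °C to rt
Reagents that add atoms: dimethyl (1-diazo-2-oxopropyl)phosphonate (Ohira–Bestmann reagent), CC(=O)C(=[N+]=[N-])P(=O)(OC)OC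
Why: Seyferth–Gilbert homologation in its Ohira–Bestmann form (methanolysis to the diazomethylphosphonate anion, addition to the aldehyde, loss of phosphate and nitrogen, 1,2-hydrogen shift) converts aryl aldehydes to terminal alkynes under mild base that benzyl ethers tolerate.

Step 9
Reactants: 10 3,4,5-trimethoxy-2,6-bis(methoxymethoxy)benzonitrile oxide; 13 2,4-bis(benzyloxy)-1-ethynylbenzene
Product: 14 5-[2,4-bis(benzyloxy)phenyl]-3-[3,4,5-trimethoxy-2,6-bis(methoxymethoxy)phenyl]isoxazole
Conditions: 13 (1.2 equiv), toluene, 80 °C, N2
Reagents that add atoms: none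
Why: A concerted, asynchronous Huisgen [3+2] cycloaddition joins the nitrile oxide carbon of 10 (future C4) to the terminal alkyne carbon of 13 (future C3) and the oxide oxygen to the aryl-bearing alkyne carbon (future C2), so the five-membered isoxazole ring closes by intermolecular cycloaddition with both ring bonds formed at once. The closest known reaction is the addition of isolable 2,6-disubstituted benzonitrile oxides such as mesitonitrile oxide to phenylacetylene, which gives 3,5-diarylisoxazoles. No stereocentre is created. The step needs regioselectivity for the 3,5- over the 3,4-diaryl isomer, which the terminal alkyne secures: its larger HOMO coefficient lies on the unsubstituted carbon, which bonds to the electrophilic nitrile oxide carbon, and the shielded aryl group and ring B avoid each other. It also needs the dipole to outlive a slow bimolecular reaction, which the two ortho OMOM groups provide by blocking furoxan dimerisation, while the temperature stays well below that of nitrile oxide to isocyanate rearrangement.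

Step 10
Reactants: 14 5-[2,4-bis(benzyloxy)phenyl]-3-[3,4,5-trimethoxy-2,6-bis(methoxymethoxy)phenyl]isoxazole
Product: 15 (Z)-3-amino-1-[2,4-bis(benzyloxy)phenyl]-3-[3,4,5-trimethoxy-2,6-bis(methoxymethoxy)phenyl]prop-2-en-1-one
Conditions: Mo(CO)6 (1.0 equiv), MeCN/H2O, 80 °C
Reagents that add atoms: none
Why: Reductive N–O cleavage of isoxazoles by zerovalent molybdenum with water as proton source is the established unmasking to the hydrogen-bonded Z β-amino enone and should leave benzyl and MOM ethers untouched.

Step 11
Reactants: 15 (Z)-3-amino-1-[2,4-bis(benzyloxy)phenyl]-3-[3,4,5-trimethoxy-2,6-bis(methoxymethoxy)phenyl]prop-2-en-1-one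
Product: 17 2-[2,4-bis(benzyloxy)phenyl]-5-hydroxy-6,7,8-trimethoxy-4H-chromen-4-one, via dihydroxy diketone 16 (not isolated)
Conditions: 3 M aq HCl, MeOH/THF, 60 °C
Reagents that add atoms: water, O
Why: Aqueous acid cleaves both MOM acetals and hydrolyses the vinylogous amide (nitrogen leaves as ammonium), after which either of the two equivalent phenols adds to the ring B ketone (6-exo-trig) and dehydration gives the chromone, as in the acid cyclodehydration that ends a Baker–Venkataraman flavone synthesis; ring B stays benzylated and so cannot close the other way.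

Step 12
Reactants: 17 2-[2,4-bis(benzyloxy)phenyl]-5-hydroxy-6,7,8-trimethoxy-4H-chromen-4-one
Product: 18 tamadone, 2-(2,4-dihydroxyphenyl)-5-hydroxy-6,7,8-trimethoxy-4H-chromen-4-one
Conditions: H2 (1 atm), 10% Pd/C, EtOAc/MeOH, rt
Reagents that add atoms: none
Why: Hydrogenolysis of aryl benzyl ethers over palladium on carbon is routine for benzyloxyflavones, whose C2–C3 double bond is a vinylogous ester that is reduced much more slowly, so stopping at the calculated hydrogen uptake should give the triol.

**Compound list**

1 | 1,2,3-trimethoxybenzene | COc1cccc(OC)c1OC | starting material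
2 | 1,5-dibromo-2,3,4-trimethoxybenzene | COc1c(Br)cc(Br)c(OC)c1OC | intermediate
3 | 2,2'-(4,5,6-trimethoxy-1,3-phenylene)bis(4,4,5,5-tetramethyl-1,3,2-dioxaborolane) | COc1c(B2OC(C)(C)C(C)(C)O2)cc(B2OC(C)(C)C(C)(C)O2)c(OC)c1OC | intermediate (not isolated)
4 | 4,5,6-trimethoxybenzene-1,3-diol | COc1c(O)cc(O)c(OC)c1OC | intermediate
5 | 1,2,3-trimethoxy-4,6-bis(methoxymethoxy)benzene | COCOc1cc(OCOC)c(OC)c(OC)c1OC | intermediate
6 | [3,4,5-trimethoxy-2,6-bis(methoxymethoxy)phenyl]lithium | [Li]c1c(OCOC)c(OC)c(OC)c(OC)c1OCOC | intermediate (not isolated)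
7 | 3,4,5-trimethoxy-2,6-bis(methoxymethoxy)benzaldehyde | COCOc1c(C=O)c(OCOC)c(OC)c(OC)c1OC | intermediate
8 | (E)-3,4,5-trimethoxy-2,6-bis(methoxymethoxy)benzaldehyde oxime | COCOc1c(/C=N/O)c(OCOC)c(OC)c(OC)c1OC | intermediate
9 | (Z)-N-hydroxy-3,4,5-trimethoxy-2,6-bis(methoxymethoxy)benzimidoyl chloride | COCOc1c(/C(Cl)=N/O)c(OCOC)c(OC)c(OC)c1OC | intermediate (not isolated)
10 | 3,4,5-trimethoxy-2,6-bis(methoxymethoxy)benzonitrile oxide | COCOc1c(C#[N+][O-])c(OCOC)c(OC)c(OC)c1OC | intermediate
11 | 2,4-dihydroxybenzaldehyde | O=Cc1ccc(O)cc1O | starting material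
12 | 2,4-bis(benzyloxy)benzaldehyde | O=Cc1ccc(OCc2ccccc2)cc1OCc1ccccc1 | intermediate
13 | 2,4-bis(benzyloxy)-1-ethynylbenzene | C#Cc1ccc(OCc2ccccc2)cc1OCc1ccccc1 | intermediate
14 | 5-[2,4-bis(benzyloxy)phenyl]-3-[3,4,5-trimethoxy-2,6-bis(methoxymethoxy)phenyl]isoxazole | COCOc1c(OC)c(OC)c(OC)c(OCOC)c1-c1cc(-c2ccc(OCc3ccccc3)cc2OCc2ccccc2)on1 | intermediate
15 | (Z)-3-amino-1-[2,4-bis(benzyloxy)phenyl]-3-[3,4,5-trimethoxy-2,6-bis(methoxymethoxy)phenyl]prop-2-en-1-one | COCOc1c(OC)c(OC)c(OC)c(OCOC)c1/C(N)=C/C(=O)c1ccc(OCc2ccccc2)cc1OCc1ccccc1 | intermediate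
16 | 1-[2,4-bis(benzyloxy)phenyl]-3-(2,6-dihydroxy-3,4,5-trimethoxyphenyl)propane-1,3-dione | COc1c(OC)c(O)c(C(=O)CC(=O)c2ccc(OCc3ccccc3)cc2OCc2ccccc2)c(O)c1OC | intermediate (not isolated)
17 | 2-[2,4-bis(benzyloxy)phenyl]-5-hydroxy-6,7,8-trimethoxy-4H-chromen-4-one | COc1c(OC)c(O)c2c(=O)cc(-c3ccc(OCc4ccccc4)cc3OCc3ccccc3)oc2c1OC | intermediate
18 | tamadone, 2-(2,4-dihydroxyphenyl)-5-hydroxy-6,7,8-trimethoxy-4H-chromen-4-one | COc1c(OC)c(O)c2c(=O)cc(-c3ccc(O)cc3O)oc2c1OC | target

**Step count and risks**

Total step count: 12. Longest linear sequence: 10 steps (steps 1–6, then 9–12); steps 7–8 form the second branch.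

Most likely to fail:

1. Step 9. The doubly ortho-shielded, electron-rich dipole may add so slowly to the electron-rich alkyne that isomerisation to the isocyanate or decomposition overtakes the cycloaddition on prolonged heating, and a small share of addition in the reverse orientation cannot be ruled out. The fallback builds the same two bonds one after the other by ionic chemistry. It sets out from 13 and 10: alkyne 13 is deprotonated (n-BuLi, THF, −78 °C) to lithium [2,4-bis(benzyloxy)phenyl]acetylide F1, which adds to the nitrile oxide carbon of 10 and forms the C4–C3 bond. Aqueous quench should give (E)-3-[2,4-bis(benzyloxy)phenyl]-1-[3,4,5-trimethoxy-2,6-bis(methoxymethoxy)phenyl]prop-2-yn-1-one oxime F2, with the hydroxyl on the alkyne side because nucleophiles add trans across nitrile oxides. A 5-endo-dig cycloisomerisation of this acetylenic oxime (catalytic AuCl3, CH2Cl2, rt) then closes the O–C2 bond and comes back to the route at 14, with the regiochemistry fixed by connectivity.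

2. Step 2. The second borylation may lag, or protodebromination may take over at the electron-rich ortho-methoxy positions, and the very electron-rich resorcinol may be degraded by alkaline peroxide. The fallback sets out from 2 and masks the oxygens while they are introduced: twofold palladium-catalysed C–O coupling with benzyl alcohol ([Pd(allyl)Cl]2, RockPhos, Cs2CO3, toluene, 90 °C) should give 1,5-bis(benzyloxy)-2,3,4-trimethoxybenzene F3. Hydrogenolysis (H2, 10% Pd/C, EtOAc, rt) then releases the diol under neutral, reducing conditions and comes back to the route at 4.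

3. Step 11. One acid treatment has to remove two acetals, hydrolyse a hindered vinylogous amide and dehydrate; if hydrolysis or dehydration lags (for instance by stalling at the chromone 4-imine salt), forcing the acid could start to cleave the benzyl ether ortho to the ring B carbonyl and open the competing closure from ring B. The fallback changes the order of unmasking and sets out from 14. The MOM groups are removed while the isoxazole is still intact and nothing can cyclise (HCl in MeOH, rt), giving 2-{5-[2,4-bis(benzyloxy)phenyl]isoxazol-3-yl}-4,5,6-trimethoxybenzene-1,3-diol F4. Reductive opening (Mo(CO)6, MeCN/H2O, 80 °C) then gives (Z)-3-amino-1-[2,4-bis(benzyloxy)phenyl]-3-(2,6-dihydroxy-3,4,5-trimethoxyphenyl)prop-2-en-1-one F5, in which the phenol is already in place, so weak acid alone (1 M aq HCl, EtOH, 50 °C) should effect closure and loss of nitrogen. The sequence comes back to the route at 17.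

**Further compounds**

F1 | step 9 | lithium [2,4-bis(benzyloxy)phenyl]acetylide | [Li]C#Cc1ccc(OCc2ccccc2)cc1OCc1ccccc1
F2 | step 9 | (E)-3-[2,4-bis(benzyloxy)phenyl]-1-[3,4,5-trimethoxy-2,6-bis(methoxymethoxy)phenyl]prop-2-yn-1-one oxime | COCOc1c(OC)c(OC)c(OC)c(OCOC)c1/C(C#Cc1ccc(OCc2ccccc2)cc1OCc1ccccc1)=N/O
F3 | step 2 | 1,5-bis(benzyloxy)-2,3,4-trimethoxybenzene | COc1c(OCc2ccccc2)cc(OCc2ccccc2)c(OC)c1OC
F4 | step 11 | 2-{5-[2,4-bis(benzyloxy)phenyl]isoxazol-3-yl}-4,5,6-trimethoxybenzene-1,3-diol | COc1c(OC)c(O)c(-c2cc(-c3ccc(OCc4ccccc4)cc3OCc3ccccc3)on2)c(O)c1OC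
F5 | step 11 | (Z)-3-amino-1-[2,4-bis(benzyloxy)phenyl]-3-(2,6-dihydroxy-3,4,5-trimethoxyphenyl)prop-2-en-1-one | COc1c(OC)c(O)c(/C(N)=C/C(=O)c2ccc(OCc3ccccc3)cc2OCc2ccccc2)c(O)c1OC
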